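The route rests on cutting the isoflavone at C4–C4a, the bond from the pyranone carbonyl to ring A. Ring A is a resorcinol ring in which C4a sits para to O7 and ortho to O1, so it is the most nucleophilic carbon that an acyl group tethered through O1–C2=C3 can reach. One Friedel–Crafts cycloacylation therefore forms C4–C4a and closes ring C; the C2 methine, the C3–aryl bond and the O1–C8a bond are carried in from the precursor. That precursor is a 2-aryl-3-aryloxyacrylic acid: C-alpha carries the silyl-protected 8-hydroxy-7-methoxy-2,2-dimethylchromen-5-yl unit (ring B with its pyran), C-beta the 3-silyloxyphenoxy group.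

Key step: step 11

Remark on geometry: the target has no stereocentre; the acrylate double bond is drawn E (aryloxy or sulfonyloxy trans to the carboxyl carbon) where that isomer should predominate, and any Z isomer would be carried along because both converge in the key step.
Remark on the precursor: in the E acid the carboxyl group is trans to the aryloxy group and cannot reach ring A; closure needs the Z acyl form, which should arise in the flask and is listed as a compound of its own.
Remark on protection: a silyl group on the 4-oxygen of the catechol would move to the neighbouring phenoxide during the basic propargylation, so this oxygen is first masked as a MOM ether and the TIPS ether is installed once no free neighbouring hydroxyl is left.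

Step 1
Reactants: 1 5-hydroxyvanillin (3,4-dihydroxy-5-methoxybenzaldehyde)
Product: 2 3-hydroxy-5-methoxy-4-(methoxymethoxy)benzaldehyde
Conditions: MOMCl (1.05 equiv), K2CO3 (1.1 equiv), acetone, 0 °C to rt
Reagents that add atoms: chloromethyl methyl ether (MOMCl), COCCl
Why: Williamson-type O-alkylation; the 4-OH is para to the formyl group and therefore the more acidic phenol, so one equivalent of carbonate should ionise it alone and the small, fast electrophile should cap it, while the acetal so formed cannot migrate to the neighbouring oxygen.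

Step 2
Reactants: 2 3-hydroxy-5-methoxy-4-(methoxymethoxy)benzaldehyde; 3 3-chloro-3-methylbut-1-yne
Product: 4 5-methoxy-4-(methoxymethoxy)-3-[(2-methylbut-3-yn-2-yl)oxy]benzaldehyde
Conditions: CuCl2·2H2O (1 mol %), DBU (1.3 equiv), MeCN, 0 °C
Reagents that add atoms: none
Why: copper-catalysed propargylic etherification of a phenol with a tertiary propargyl chloride (substitution through a copper acetylide/allenylidene species), which should outrun elimination at 0 °C and leaves the aldehyde and the MOM ether untouched.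

Step 3
Reactants: 4 5-methoxy-4-(methoxymethoxy)-3-[(2-methylbut-3-yn-2-yl)oxy]benzaldehyde
Product: 6 7-methoxy-8-(methoxymethoxy)-2,2-dimethyl-2H-chromene-5-carbaldehyde, via allenyl phenol 5 (not isolated)
Conditions: o-xylene, BHT (cat.), 145 °C
Reagents that add atoms: none
Why: aryl propargyl ether Claisen rearrangement to the only free ortho carbon (the other ortho carbon bears the MOM ether) gives allenyl phenol 5 after enolisation, and a 1,5-hydrogen shift followed by oxa-6π electrocyclisation should close the 2,2-dimethyl-2H-chromene.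

Step 4
Reactants: 6 7-methoxy-8-(methoxymethoxy)-2,2-dimethyl-2H-chromene-5-carbaldehyde
Product: 7 8-hydroxy-7-methoxy-2,2-dimethyl-2H-chromene-5-carbaldehyde
Conditions: 3 M aq. HCl, THF, 50 °C
Reagents that add atoms: none
Why: acid-catalysed hydrolysis of the phenolic MOM acetal; the formyl group on the same ring lowers the basicity of the chromene alkene, so it should survive dilute acid.

Step 5
Reactants: 7 8-hydroxy-7-methoxy-2,2-dimethyl-2H-chromene-5-carbaldehyde
Product: 8 7-methoxy-2,2-dimethyl-8-(triisopropylsilyloxy)-2H-chromene-5-carbaldehyde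
Conditions: TIPSCl (1.3 equiv), imidazole (2.5 equiv), DMF, rt to 40 °C
Reagents that add atoms: chlorotriisopropylsilane (TIPSCl), CC(C)[Si](Cl)(C(C)C)C(C)C
Why: silylation of the single remaining phenol with a silyl chloride and imidazole; with no free neighbouring hydroxyl left, the silyl ether can no longer migrate.

Step 6
Reactants: 8 7-methoxy-2,2-dimethyl-8-(triisopropylsilyloxy)-2H-chromene-5-carbaldehyde; 9 ethyl diazoacetate
Product: 10 ethyl (2Z)-3-hydroxy-2-[7-methoxy-2,2-dimethyl-8-(triisopropylsilyloxy)-2H-chromen-5-yl]prop-2-enoate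
Conditions: HBF4·OEt2 (10 mol %), CH2Cl2, −78 °C, slow addition of 9, then to rt
Reagents that add atoms: none
Why: Brønsted acid-catalysed aldehyde–diazoacetate homologation (a Roskamp-type reaction steered to 1,2-aryl shift): addition of 9 to the protonated aldehyde gives a β-hydroxy diazonium ion, the para-silyloxy aryl group migrates with loss of N2 in preference to hydride, and the α-formyl ester should be obtained as its hydrogen-bonded Z enol.

Step 7
Reactants: 10 ethyl (2Z)-3-hydroxy-2-[7-methoxy-2,2-dimethyl-8-(triisopropylsilyloxy)-2H-chromen-5-yl]prop-2-enoate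
Product: 11 ethyl (2E)-2-[7-methoxy-2,2-dimethyl-8-(triisopropylsilyloxy)-2H-chromen-5-yl]-3-(tosyloxy)prop-2-enoate
Conditions: TsCl (1.3 equiv), N-methylimidazole (1.5 equiv), Et3N (1.5 equiv), CH2Cl2, 0 °C
Reagents that add atoms: p-toluenesulfonyl chloride (TsCl), Cc1ccc(cc1)S(Cl)(=O)=O
Why: O-sulfonylation of the enol under amine/N-methylimidazole activation, non-chelating conditions that should favour the E enol tosylate.

Step 8
Reactants: 12 resorcinol
Product: 13 3-(triisopropylsilyloxy)phenol
Conditions: TIPSCl (1.0 equiv), imidazole (1.2 equiv), 12 (3 equiv), DMF, 0 °C to rt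
Reagents that add atoms: chlorotriisopropylsilane (TIPSCl), CC(C)[Si](Cl)(C(C)C)C(C)C
Why: statistical monosilylation of a symmetrical diol, steered to the mono-ether by an excess of resorcinol that is washed out with water.

Step 9
Reactants: 11 ethyl (2E)-2-[7-methoxy-2,2-dimethyl-8-(triisopropylsilyloxy)-2H-chromen-5-yl]-3-(tosyloxy)prop-2-enoate; 13 3-(triisopropylsilyloxy)phenol
Product: 14 ethyl (2E)-2-[7-methoxy-2,2-dimethyl-8-(triisopropylsilyloxy)-2H-chromen-5-yl]-3-[3-(triisopropylsilyloxy)phenoxy]prop-2-enoate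
Conditions: K2CO3 (1.5 equiv), DABCO (10 mol %), MeCN, 0 °C to rt
Reagents that add atoms: none
Why: nucleophilic vinylic substitution by addition–elimination at the β-carbon of the acceptor alkene, with DABCO as nucleophilic catalyst, should replace tosylate by the phenoxide and give the thermodynamically preferred E vinylogous carbonate.

Step 10
Reactants: 14 ethyl (2E)-2-[7-methoxy-2,2-dimethyl-8-(triisopropylsilyloxy)-2H-chromen-5-yl]-3-[3-(triisopropylsilyloxy)phenoxy]prop-2-enoate
Product: 15 (2E)-2-[7-methoxy-2,2-dimethyl-8-(triisopropylsilyloxy)-2H-chromen-5-yl]-3-[3-(triisopropylsilyloxy)phenoxy]prop-2-enoic acid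
Conditions: LiOH·H2O (3 equiv), THF/H2O 3:1, rt; then 1 M HCl to pH 3 at 0 °C
Reagents that add atoms: lithium hydroxide (its oxygen ends up in the carboxyl group), [Li+].[OH-]
Why: saponification of the ethyl ester with LiOH at room temperature, conditions that hindered aryl TIPS ethers and the aryl vinyl ether should withstand.

Step 11
Reactants: 15 (2E)-2-[7-methoxy-2,2-dimethyl-8-(triisopropylsilyloxy)-2H-chromen-5-yl]-3-[3-(triisopropylsilyloxy)phenoxy]prop-2-enoic acid
Product: 18 3-[7-methoxy-2,2-dimethyl-8-(triisopropylsilyloxy)-2H-chromen-5-yl]-7-(triisopropylsilyloxy)-4H-chromen-4-one, via E-acyl chloride 16 (not isolated), via Z-acyl chloride 17 (not isolated)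
Conditions: 1-chloro-N,N,2-trimethylprop-1-en-1-amine (1.2 equiv), CH2Cl2, 0 °C; then 2,6-di-tert-butyl-4-methylpyridine (1.5 equiv), SnCl4 (2.5 equiv), CH2Cl2 (0.01 M), −40 to 0 °C
Reagents that add atoms: none
Why: The acid is turned under neutral conditions into E-acyl chloride 16, and SnCl4 ionises it to an acylium ion whose ketene–oxocarbenium resonance form (ArO+=CH–C(Ar)=C=O) has a single bond between C-alpha and C-beta, so rotation should give the Z-acyl species 17 with the acyl carbon next to ring A. The acylium carbon is then attacked by the ring A carbon that is ortho to the vinyl ether oxygen and para to the silyloxy group, and loss of a proton from the arenium ion gives the chromone; this is an intramolecular Friedel–Crafts acylation, the reaction type by which 3-aryloxyacrylic acids are known to give chromones. Ring C closes in a 6-exo mode (exo-dig at the linear acylium carbon), the new bond being C4–C4a. No stereocentre is formed, and the alkene geometry is erased because the double bond becomes the endocyclic C2=C3 bond. Regioselectivity for the carbon para to the silyloxy group should come from its stronger activation and from the bulky triisopropylsilyl group, which shields the carbon between the two oxygens. Chemoselectivity should come from the hindered pyridine, which takes up HCl before it can add to the chromene alkene, from high dilution against intermolecular acylation of that alkene, and from the geometry of ring B, whose alkene could only close a five-membered ring through an unstabilised cation.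

Step 12
Reactants: 18 3-[7-methoxy-2,2-dimethyl-8-(triisopropylsilyloxy)-2H-chromen-5-yl]-7-(triisopropylsilyloxy)-4H-chromen-4-one
Product: 19 7-hydroxy-3-(8-hydroxy-7-methoxy-2,2-dimethyl-2H-chromen-5-yl)-4H-chromen-4-one (target, CNP0338889.0)
Conditions: TBAF (2.5 equiv), AcOH (2.5 equiv), THF, 0 °C to rt
Reagents that add atoms: none
Why: fluoride-driven cleavage of both aryl silyl ethers (formation of the strong Si–F bond), buffered with AcOH so that the base-sensitive pyranone is not exposed to free fluoride or phenoxide base.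

Compound list
1 | 5-hydroxyvanillin (3,4-dihydroxy-5-methoxybenzaldehyde) | COc1cc(C=O)cc(O)c1O | starting material
2 | 3-hydroxy-5-methoxy-4-(methoxymethoxy)benzaldehyde | COCOc1c(O)cc(C=O)cc1OC | intermediate
3 | 3-chloro-3-methylbut-1-yne | CC(C)(Cl)C#C | starting material
4 | 5-methoxy-4-(methoxymethoxy)-3-[(2-methylbut-3-yn-2-yl)oxy]benzaldehyde | COCOc1c(OC(C)(C)C#C)cc(C=O)cc1OC | intermediate
5 | 3-hydroxy-5-methoxy-4-(methoxymethoxy)-2-(3-methylbuta-1,2-dien-1-yl)benzaldehyde (allenyl phenol) | COCOc1c(OC)cc(C=O)c(C=C=C(C)C)c1O | intermediate (not isolated)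
6 | 7-methoxy-8-(methoxymethoxy)-2,2-dimethyl-2H-chromene-5-carbaldehyde | COCOc1c(OC)cc(C=O)c2C=CC(C)(C)Oc12 | intermediate
7 | 8-hydroxy-7-methoxy-2,2-dimethyl-2H-chromene-5-carbaldehyde | COc1cc(C=O)c2C=CC(C)(C)Oc2c1O | intermediate
8 | 7-methoxy-2,2-dimethyl-8-(triisopropylsilyloxy)-2H-chromene-5-carbaldehyde | COc1cc(C=O)c2C=CC(C)(C)Oc2c1O[Si](C(C)C)(C(C)C)C(C)C | intermediate
9 | ethyl diazoacetate | CCOC(=O)C=[N+]=[N-] | starting material
10 | ethyl (2Z)-3-hydroxy-2-[7-methoxy-2,2-dimethyl-8-(triisopropylsilyloxy)-2H-chromen-5-yl]prop-2-enoate | CCOC(=O)/C(=C\O)c1cc(OC)c(O[Si](C(C)C)(C(C)C)C(C)C)c2OC(C)(C)C=Cc12 | intermediate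
11 | ethyl (2E)-2-[7-methoxy-2,2-dimethyl-8-(triisopropylsilyloxy)-2H-chromen-5-yl]-3-(tosyloxy)prop-2-enoate | CCOC(=O)/C(=C/OS(=O)(=O)c1ccc(C)cc1)c1cc(OC)c(O[Si](C(C)C)(C(C)C)C(C)C)c2OC(C)(C)C=Cc12 | intermediate
12 | resorcinol | Oc1cccc(O)c1 | starting material
13 | 3-(triisopropylsilyloxy)phenol | CC(C)[Si](Oc1cccc(O)c1)(C(C)C)C(C)C | intermediate
14 | ethyl (2E)-2-[7-methoxy-2,2-dimethyl-8-(triisopropylsilyloxy)-2H-chromen-5-yl]-3-[3-(triisopropylsilyloxy)phenoxy]prop-2-enoate | CCOC(=O)/C(=C/Oc1cccc(O[Si](C(C)C)(C(C)C)C(C)C)c1)c1cc(OC)c(O[Si](C(C)C)(C(C)C)C(C)C)c2OC(C)(C)C=Cc12 | intermediate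
15 | (2E)-2-[7-methoxy-2,2-dimethyl-8-(triisopropylsilyloxy)-2H-chromen-5-yl]-3-[3-(triisopropylsilyloxy)phenoxy]prop-2-enoic acid | OC(=O)/C(=C/Oc1cccc(O[Si](C(C)C)(C(C)C)C(C)C)c1)c1cc(OC)c(O[Si](C(C)C)(C(C)C)C(C)C)c2OC(C)(C)C=Cc12 | intermediate
16 | (2E)-2-[7-methoxy-2,2-dimethyl-8-(triisopropylsilyloxy)-2H-chromen-5-yl]-3-[3-(triisopropylsilyloxy)phenoxy]prop-2-enoyl chloride | ClC(=O)/C(=C/Oc1cccc(O[Si](C(C)C)(C(C)C)C(C)C)c1)c1cc(OC)c(O[Si](C(C)C)(C(C)C)C(C)C)c2OC(C)(C)C=Cc12 | intermediate (not isolated)
17 | (2Z)-2-[7-methoxy-2,2-dimethyl-8-(triisopropylsilyloxy)-2H-chromen-5-yl]-3-[3-(triisopropylsilyloxy)phenoxy]prop-2-enoyl chloride | ClC(=O)/C(=C\Oc1cccc(O[Si](C(C)C)(C(C)C)C(C)C)c1)c1cc(OC)c(O[Si](C(C)C)(C(C)C)C(C)C)c2OC(C)(C)C=Cc12 | intermediate (not isolated)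
18 | 3-[7-methoxy-2,2-dimethyl-8-(triisopropylsilyloxy)-2H-chromen-5-yl]-7-(triisopropylsilyloxy)-4H-chromen-4-one | CC(C)[Si](Oc1ccc2c(c1)occ(-c1cc(OC)c(O[Si](C(C)C)(C(C)C)C(C)C)c3OC(C)(C)C=Cc13)c2=O)(C(C)C)C(C)C | intermediate
19 | 7-hydroxy-3-(8-hydroxy-7-methoxy-2,2-dimethyl-2H-chromen-5-yl)-4H-chromen-4-one | COc1cc(-c2coc3cc(O)ccc3c2=O)c2c(c1O)OC(C)(C)C=C2 | target

Total step count: 12.
Longest linear sequence: 11 steps (steps 1–7 and 9–12, from 5-hydroxyvanillin); step 8 is the side branch from resorcinol.

Steps most likely to fail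

Step 11 (key cycloacylation). What may go wrong: acylation at the ring A carbon between the two oxygens, loss of a silyl ether under the Lewis acid, or cationic attack on the chromene alkene. The fallback makes the isoflavone by oxidative chalcone rearrangement, which builds the C3–aryl bond by 1,2-aryl shift and closes ring C at oxygen. It sets out from 6 and comes back at 19. Aldehyde 6 is condensed in a Claisen–Schmidt reaction (KOH, EtOH, rt) with 1-[2-hydroxy-4-(methoxymethoxy)phenyl]ethanone F1, itself made from commercial 2,4-dihydroxyacetophenone (CC(=O)c1ccc(O)cc1O) with MOMCl and K2CO3 in acetone. This should give (2E)-1-[2-hydroxy-4-(methoxymethoxy)phenyl]-3-[7-methoxy-8-(methoxymethoxy)-2,2-dimethyl-2H-chromen-5-yl]prop-2-en-1-one F2. Treatment with Tl(NO3)3·3H2O in MeOH/CH(OMe)3 at rt should bring about the oxidative 1,2-shift of the para-oxygenated ring B and give racemic 1-[2-hydroxy-4-(methoxymethoxy)phenyl]-3,3-dimethoxy-2-[7-methoxy-8-(methoxymethoxy)-2,2-dimethyl-2H-chromen-5-yl]propan-1-one F3. HCl in MeOH at 50 °C should then close ring C with loss of methanol and remove both MOM groups to give 19.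

Step 6 (homologation with aryl shift). What may go wrong: hydride migration in place of aryl migration (leading to the β-keto ester), or acid-induced loss of the silyl ether and oligomerisation through the chromene alkene. The fallback is a stepwise one-carbon homologation followed by Claisen formylation. It sets out from 8 and comes back at 10. Wittig methoxymethylenation of 8 (Ph3P(CH2OMe)Cl, KN(SiMe3)2, THF, 0 °C) should give 7-methoxy-5-[(E)-2-methoxyethenyl]-2,2-dimethyl-8-(triisopropylsilyloxy)-2H-chromene F4 (an E/Z mixture is expected, E drawn). Mild hydrolysis (HCO2H, THF/H2O, rt) should give [7-methoxy-2,2-dimethyl-8-(triisopropylsilyloxy)-2H-chromen-5-yl]acetaldehyde F5. Pinnick oxidation (NaClO2, NaH2PO4, 2-methylbut-2-ene, t-BuOH/H2O) should give [7-methoxy-2,2-dimethyl-8-(triisopropylsilyloxy)-2H-chromen-5-yl]acetic acid F6. Esterification (EtOH, EDC·HCl, DMAP, CH2Cl2) should give ethyl [7-methoxy-2,2-dimethyl-8-(triisopropylsilyloxy)-2H-chromen-5-yl]acetate F7. Formylation (NaH, HCO2Et, THF, 0 °C to rt, mild acidic work-up) should then give 10.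

Step 9 (vinylic substitution). What may go wrong: attack of the phenoxide on sulfur in place of the β-carbon (sulfonyl transfer that regenerates the enolate of 10), or silyl transfer between phenoxides. The fallback uses a leaving group that has no second electrophilic centre. It sets out from 10 and comes back at 14. Vilsmeier-type chlorination of 10 ((COCl)2, DMF, CH2Cl2, 0 °C) should give ethyl (2E)-3-chloro-2-[7-methoxy-2,2-dimethyl-8-(triisopropylsilyloxy)-2H-chromen-5-yl]prop-2-enoate F8 (geometry not critical, E drawn). Addition–elimination with 13 (K2CO3, MeCN, rt) should then give 14.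

Further compounds
F1 | step 11 | 1-[2-hydroxy-4-(methoxymethoxy)phenyl]ethanone | CC(=O)c1ccc(OCOC)cc1O
F2 | step 11 | (2E)-1-[2-hydroxy-4-(methoxymethoxy)phenyl]-3-[7-methoxy-8-(methoxymethoxy)-2,2-dimethyl-2H-chromen-5-yl]prop-2-en-1-one | COCOc1ccc(C(=O)/C=C/c2cc(OC)c(OCOC)c3OC(C)(C)C=Cc23)c(O)c1
F3 | step 11 | 1-[2-hydroxy-4-(methoxymethoxy)phenyl]-3,3-dimethoxy-2-[7-methoxy-8-(methoxymethoxy)-2,2-dimethyl-2H-chromen-5-yl]propan-1-one (racemic) | COCOc1ccc(C(=O)C(C(OC)OC)c2cc(OC)c(OCOC)c3OC(C)(C)C=Cc23)c(O)c1
F4 | step 6 | 7-methoxy-5-[(E)-2-methoxyethenyl]-2,2-dimethyl-8-(triisopropylsilyloxy)-2H-chromene | CO/C=C/c1cc(OC)c(O[Si](C(C)C)(C(C)C)C(C)C)c2OC(C)(C)C=Cc12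
F5 | step 6 | [7-methoxy-2,2-dimethyl-8-(triisopropylsilyloxy)-2H-chromen-5-yl]acetaldehyde | O=CCc1cc(OC)c(O[Si](C(C)C)(C(C)C)C(C)C)c2OC(C)(C)C=Cc12
F6 | step 6 | [7-methoxy-2,2-dimethyl-8-(triisopropylsilyloxy)-2H-chromen-5-yl]acetic acid | OC(=O)Cc1cc(OC)c(O[Si](C(C)C)(C(C)C)C(C)C)c2OC(C)(C)C=Cc12
F7 | step 6 | ethyl [7-methoxy-2,2-dimethyl-8-(triisopropylsilyloxy)-2H-chromen-5-yl]acetate | CCOC(=O)Cc1cc(OC)c(O[Si](C(C)C)(C(C)C)C(C)C)c2OC(C)(C)C=Cc12
F8 | step 9 | ethyl (2E)-3-chloro-2-[7-methoxy-2,2-dimethyl-8-(triisopropylsilyloxy)-2H-chromen-5-yl]prop-2-enoate | CCOC(=O)/C(=C/Cl)c1cc(OC)c(O[Si](C(C)C)(C(C)C)C(C)C)c2OC(C)(C)C=Cc12
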